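The flavanone is cut at the C3–C4 bond of the dihydropyranone ring C. Ring C is closed by an enantioselective Rh-catalysed intramolecular hydroacylation: the formyl C–H of an achiral 2-[(1-arylvinyl)oxy]benzaldehyde adds across its 1,1-disubstituted enol ether, joining the acyl carbon (C4) to the CH2 terminus (C3) and delivering hydride to C2, so ring and sole stereocentre arise together. The step exploits that C2, carrying O1, the B-ring aryl and one H, lies β to the C4 ketone. The enol ether comes from an aryl ester by titanium methylenation; the geranyl group is placed early on a symmetric phloroglucinol ether, which settles the 6- versus 8-position.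

Key step: step 9

Remarks on the chemistry:
- "Geranyl" stands for (2E)-3,7-dimethylocta-2,6-dien-1-yl and MOM for methoxymethyl. The stereocentre of the target (C2) is S.
- Which antipode of the bisphosphine gives the 2S product has to be found by experiment.
- Compounds 1, 4 and 8 are taken as commercially available.

Step 1
Reactants: 1 phloroglucinol
Product: 2 3,5-bis(methoxymethoxy)phenol
Conditions: MOMCl (2.0 equiv), i-Pr2NEt (2.2 equiv), DMF, 0 °C → rt; chromatography
Reagents that add atoms: chloromethyl methyl ether (MOMCl), COCCl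
Why: Williamson-type O-alkylation of the threefold-symmetric triphenol with two equivalents of MOMCl should give the bis-acetal as the main component of a statistical mixture that is separable by chromatography, the mono- and tris-ethers being recyclable.

Step 2
Reactants: 2 3,5-bis(methoxymethoxy)phenol
Product: 3 [3,5-bis(methoxymethoxy)phenoxy]triisopropylsilane
Conditions: TIPSCl, imidazole, DMF, rt
Reagents that add atoms: chlorotriisopropylsilane (TIPSCl), CC(C)[Si](Cl)(C(C)C)C(C)C
Why: Standard silylation of the remaining phenol; the bulky TIPS ether withstands n-BuLi, shields its own ortho positions and is later removed by fluoride without touching the MOM acetals.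

Step 3
Reactants: 3 [3,5-bis(methoxymethoxy)phenoxy]triisopropylsilane; 4 geranyl bromide
Product: 6 [4-geranyl-3,5-bis(methoxymethoxy)phenoxy]triisopropylsilane, via aryllithium 5 (not isolated)
Conditions: n-BuLi, THF, 0 °C; then CuI (10 mol %), 4, −78 °C → rt
Reagents that add atoms: none
Why: Directed ortho-metalation occurs at the only position flanked by two MOM ethers (cooperative chelation), and Cu-catalysed SN2 alkylation of aryllithium 5 with the primary allylic bromide should install the geranyl group with the E geometry retained.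

Step 4
Reactants: 6 [4-geranyl-3,5-bis(methoxymethoxy)phenoxy]triisopropylsilane
Product: 7 4-geranyl-3,5-bis(methoxymethoxy)phenol
Conditions: TBAF, THF, 0 °C; H2O
Reagents that add atoms: none
Why: Fluoride-mediated Si–O cleavage of the aryl silyl ether is chemoselective in the presence of the MOM acetals and the diene.

Step 5
Reactants: 8 3-hydroxy-4,5-dimethoxybenzoic acid
Product: 10 3,4-dimethoxy-5-(methoxymethoxy)benzoic acid, via MOM ester 9 (not isolated)
Conditions: MOMCl (2.5 equiv), i-Pr2NEt, CH2Cl2, 0 °C → rt; evaporate; LiOH, THF/MeOH/H2O, rt; 1 M HCl to pH 4, 0 °C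
Reagents that add atoms: chloromethyl methyl ether (MOMCl), COCCl; lithium hydroxide, [Li+].[OH-]
Why: Double O-alkylation (phenol and carboxylate) with MOMCl followed by saponification of the labile MOM ester leaves only the phenolic MOM ether, the acid being liberated at pH 4 to spare the acetal.

Step 6
Reactants: 7 4-geranyl-3,5-bis(methoxymethoxy)phenol; 10 3,4-dimethoxy-5-(methoxymethoxy)benzoic acid
Product: 11 4-geranyl-3,5-bis(methoxymethoxy)phenyl 3,4-dimethoxy-5-(methoxymethoxy)benzoate
Conditions: EDC·HCl, DMAP, CH2Cl2, rt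
Reagents that add atoms: none
Why: Steglich esterification (carbodiimide/DMAP) acylates the unhindered phenol under near-neutral conditions compatible with the acetals.

Step 7
Reactants: 11 4-geranyl-3,5-bis(methoxymethoxy)phenyl 3,4-dimethoxy-5-(methoxymethoxy)benzoate
Product: 12 5-{1-[4-geranyl-3,5-bis(methoxymethoxy)phenoxy]ethenyl}-1,2-dimethoxy-3-(methoxymethoxy)benzene
Conditions: Cp2TiMe2 (2.5 equiv), toluene, 65 °C, dark; chromatography on Et3N-deactivated silica
Reagents that add atoms: dimethyltitanocene (Petasis reagent), C[Ti](C)(C1C=CC=C1)C1C=CC=C1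
Why: Petasis methylenation: Cp2Ti=CH2 generated thermally from Cp2TiMe2 undergoes [2+2]/retro-[2+2] with the aryl ester carbonyl to give the 1-aryloxy-1-arylethene, and the non-Lewis-acidic reagent tolerates MOM ethers and the trisubstituted alkenes.

Step 8
Reactants: 12 5-{1-[4-geranyl-3,5-bis(methoxymethoxy)phenoxy]ethenyl}-1,2-dimethoxy-3-(methoxymethoxy)benzene
Product: 14 6-({1-[3,4-dimethoxy-5-(methoxymethoxy)phenyl]ethenyl}oxy)-3-geranyl-2,4-bis(methoxymethoxy)benzaldehyde, via aryllithium 13 (not isolated)
Conditions: s-BuLi, TMEDA, THF, −78 °C; then DMF, −78 → 0 °C; H2O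
Reagents that add atoms: N,N-dimethylformamide, CN(C)C=O
Why: Directed ortho-metalation at one of the two equivalent A-ring C–H positions, each flanked by a MOM ether and the aryloxy oxygen and therefore the most acidic ring sites, followed by formylation of aryllithium 13 with DMF; the fast s-BuLi/TMEDA system at low temperature is chosen to outrun addition to the styrenyl enol ether.

Step 9
Reactants: 14 6-({1-[3,4-dimethoxy-5-(methoxymethoxy)phenyl]ethenyl}oxy)-3-geranyl-2,4-bis(methoxymethoxy)benzaldehyde
Product: 15 (2S)-2-[3,4-dimethoxy-5-(methoxymethoxy)phenyl]-6-geranyl-5,7-bis(methoxymethoxy)chroman-4-one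
Conditions: [Rh(cod)Cl]2 (2.5 mol %), DTBM-SEGPHOS (5 mol %, antipode chosen for the 2S configuration), NaBArF4 (5 mol %), 1,4-dioxane, 60 °C
Reagents that add atoms: none
Why: Proposed new method: Rh(I) inserts into the formyl C–H to give an acyl–Rh(III) hydride held next to the enol ether by the tether, the C=CH2 unit inserts into Rh–H with hydride going to the oxygen- and aryl-bearing carbon (the future C2), and C–C reductive elimination from the resulting seven-membered acyl(alkyl)rhodacycle forms C3–C4. The closest known reaction type is the enantioselective Rh/bisphosphine endo-hydroacylation of 1,1-disubstituted alkenes in ortho-allylbenzaldehydes (giving 3-substituted tetralones) and in N-vinyl- and N-allyl-indole-2-carboxaldehydes; an O-tethered 1-aryl enol ether has not been used in it, hence the label. Ring C is closed in a formal 6-endo-trig mode, the acyl carbon bonding to the terminal CH2. The C2 stereocentre is created in the hydride insertion, whose alkene face is selected by the chiral bisphosphine on Rh (catalyst control, the substrate being achiral). The step needs endo over exo regioselectivity and chemoselectivity over decarbonylation and over the geranyl alkenes: the exo path would require a tertiary alkyl–Rh and reductive elimination to a quaternary centre, the enol ether has no allylic hydrogen and cannot isomerise, the ortho MOM oxygen can stabilise the acyl–Rh species, and the remote trisubstituted geranyl alkenes cannot chelate and insert far more slowly.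

Step 10
Reactants: 15 (2S)-2-[3,4-dimethoxy-5-(methoxymethoxy)phenyl]-6-geranyl-5,7-bis(methoxymethoxy)chroman-4-one
Product: 16 (2S)-6-geranyl-5,7-dihydroxy-2-(3-hydroxy-4,5-dimethoxyphenyl)chroman-4-one (CNP0228243.1)
Conditions: 3 M aq. HCl, MeOH/THF, 45 °C
Reagents that add atoms: none
Why: Acid-catalysed acetal cleavage (transacetalisation to dimethoxymethane) removes all three MOM groups under conditions customary for geranylated flavanones, and the C2 stereocentre, which epimerises mainly by base-induced retro-oxa-Michael opening, should be retained.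

Compound list
1 | phloroglucinol (benzene-1,3,5-triol) | Oc1cc(O)cc(O)c1 | starting material
2 | 3,5-bis(methoxymethoxy)phenol | COCOc1cc(O)cc(OCOC)c1 | intermediate
3 | [3,5-bis(methoxymethoxy)phenoxy]triisopropylsilane | COCOc1cc(O[Si](C(C)C)(C(C)C)C(C)C)cc(OCOC)c1 | intermediate
4 | geranyl bromide, (2E)-1-bromo-3,7-dimethylocta-2,6-diene | BrC/C=C(\C)CCC=C(C)C | starting material
5 | [2,6-bis(methoxymethoxy)-4-(triisopropylsilyloxy)phenyl]lithium | [Li]c1c(OCOC)cc(O[Si](C(C)C)(C(C)C)C(C)C)cc1OCOC | intermediate (not isolated)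
6 | [4-geranyl-3,5-bis(methoxymethoxy)phenoxy]triisopropylsilane | COCOc1cc(O[Si](C(C)C)(C(C)C)C(C)C)cc(OCOC)c1C/C=C(\C)CCC=C(C)C | intermediate
7 | 4-geranyl-3,5-bis(methoxymethoxy)phenol | COCOc1cc(O)cc(OCOC)c1C/C=C(\C)CCC=C(C)C | intermediate
8 | 3-hydroxy-4,5-dimethoxybenzoic acid | COc1cc(C(=O)O)cc(O)c1OC | starting material
9 | methoxymethyl 3,4-dimethoxy-5-(methoxymethoxy)benzoate | COCOC(=O)c1cc(OC)c(OC)c(OCOC)c1 | intermediate (not isolated)
10 | 3,4-dimethoxy-5-(methoxymethoxy)benzoic acid | COCOc1cc(C(=O)O)cc(OC)c1OC | intermediate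
11 | 4-geranyl-3,5-bis(methoxymethoxy)phenyl 3,4-dimethoxy-5-(methoxymethoxy)benzoate | COCOc1cc(OC(=O)c2cc(OC)c(OC)c(OCOC)c2)cc(OCOC)c1C/C=C(\C)CCC=C(C)C | intermediate
12 | 5-{1-[4-geranyl-3,5-bis(methoxymethoxy)phenoxy]ethenyl}-1,2-dimethoxy-3-(methoxymethoxy)benzene | COCOc1cc(OC(=C)c2cc(OC)c(OC)c(OCOC)c2)cc(OCOC)c1C/C=C(\C)CCC=C(C)C | intermediate
13 | A-ring aryllithium of 12 (Li between the enol ether oxygen and a MOM ether) | [Li]c1c(OC(=C)c2cc(OC)c(OC)c(OCOC)c2)cc(OCOC)c(C/C=C(\C)CCC=C(C)C)c1OCOC | intermediate (not isolated)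
14 | 6-({1-[3,4-dimethoxy-5-(methoxymethoxy)phenyl]ethenyl}oxy)-3-geranyl-2,4-bis(methoxymethoxy)benzaldehyde | O=Cc1c(OC(=C)c2cc(OC)c(OC)c(OCOC)c2)cc(OCOC)c(C/C=C(\C)CCC=C(C)C)c1OCOC | intermediate
15 | (2S)-2-[3,4-dimethoxy-5-(methoxymethoxy)phenyl]-6-geranyl-5,7-bis(methoxymethoxy)chroman-4-one | COc1cc([C@@H]2CC(=O)c3c(cc(OCOC)c(C/C=C(\C)CCC=C(C)C)c3OCOC)O2)cc(OCOC)c1OC | intermediate
16 | (2S)-6-geranyl-5,7-dihydroxy-2-(3-hydroxy-4,5-dimethoxyphenyl)chroman-4-one (CNP0228243.1) | COc1cc([C@@H]2CC(=O)c3c(cc(O)c(C/C=C(\C)CCC=C(C)C)c3O)O2)cc(O)c1OC | target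

Total step count: 10. Longest linear sequence: 9 steps (1, 2, 3, 4, 6, 7, 8, 9, 10); step 5 is a one-step branch.

Steps most likely to fail

1. Step 9 (Proposed new method). What may go wrong: decarbonylation of the acyl–Rh hydride before insertion, β-aryloxy elimination from the alkyl–Rh intermediate with loss of the B-ring as a styrene, poor facial selectivity in the hydride insertion, or hydrolysis of the enol ether by traces of acid. The fallback uses known chemistry, sets out from phenol 7 and comes back at 15, with the stereocentre set beforehand.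
   - Phenol 7 would be ortho-formylated (MgCl2, Et3N, paraformaldehyde, MeCN, reflux) to 3-geranyl-6-hydroxy-2,4-bis(methoxymethoxy)benzaldehyde F1.
   - Commercial 1-(3-hydroxy-4,5-dimethoxyphenyl)ethanone F2 would be protected (MOMCl, i-Pr2NEt) as 1-[3,4-dimethoxy-5-(methoxymethoxy)phenyl]ethanone F3.
   - F3 would be brominated through its silyl enol ether (TMSOTf, Et3N; then NBS) to 2-bromo-1-[3,4-dimethoxy-5-(methoxymethoxy)phenyl]ethanone F4.
   - CBS reduction (BH3·SMe2, oxazaborolidine antipode chosen to give the S alcohol) would give (1S)-2-bromo-1-[3,4-dimethoxy-5-(methoxymethoxy)phenyl]ethanol F5.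
   - Mitsunobu etherification of F1 with F5 (PPh3, DIAD, toluene, 0 °C) should proceed with inversion to 6-{(1R)-2-bromo-1-[3,4-dimethoxy-5-(methoxymethoxy)phenyl]ethoxy}-3-geranyl-2,4-bis(methoxymethoxy)benzaldehyde F6.
   - The C3–C4 bond would then be closed by the known NHC-catalysed intramolecular acyl-anion alkylation of 2-(2-haloethoxy)benzaldehydes (triazolium or thiazolium precatalyst, Cs2CO3, dioxane, 60 °C). The Breslow intermediate displaces the primary bromide and the C2 configuration is untouched, giving 15.

2. Step 8. What may go wrong: addition of the alkyllithium across the 1-aryloxystyrene double bond (carbolithiation), or competing metalation ortho to the B-ring MOM ether or at the benzylic/allylic CH2 of the geranyl chain. The fallback replaces deprotonation by halogen–metal exchange, sets out from phenol 7 and comes back at 14.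
   - Phenol 7 would be mono-iodinated at one of its two equivalent ortho positions (NIS, DMF, −20 °C) to 4-geranyl-2-iodo-3,5-bis(methoxymethoxy)phenol F7.
   - F7 would be esterified with acid 10 (EDC·HCl, DMAP) to 4-geranyl-2-iodo-3,5-bis(methoxymethoxy)phenyl 3,4-dimethoxy-5-(methoxymethoxy)benzoate F8.
   - F8 would be methylenated (Cp2TiMe2, toluene, 65 °C) to 5-{1-[4-geranyl-2-iodo-3,5-bis(methoxymethoxy)phenoxy]ethenyl}-1,2-dimethoxy-3-(methoxymethoxy)benzene F9.
   - Iodine–magnesium exchange (i-PrMgCl·LiCl, THF, 0 °C) and quenching with DMF would then give 14 without any alkyllithium meeting the enol ether.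

3. Step 10. What may go wrong: acid-promoted cyclisation of the geranyl chain onto the flanking C5/C7 phenols, erosion of the C2 configuration through ring opening to the chalcone on prolonged exposure to protic acid, or incomplete loss of the hindered 5-O-MOM group. The fallback avoids protic acid, sets out from 15 and comes back at 16.
   - The acetals would be exchanged for silyl groups under non-protic conditions (TMSOTf, 2,2′-bipyridyl, CH2Cl2, 0 °C) to give (2S)-2-{3,4-dimethoxy-5-[(trimethylsilyl)oxy]phenyl}-6-geranyl-5,7-bis[(trimethylsilyl)oxy]chroman-4-one F10.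
   - The aryl silyl ethers would then be hydrolysed under neutral aqueous conditions (H2O/THF, rt) to 16.

Further compounds
F1 | step 9 | 3-geranyl-6-hydroxy-2,4-bis(methoxymethoxy)benzaldehyde | O=Cc1c(O)cc(OCOC)c(C/C=C(\C)CCC=C(C)C)c1OCOC
F2 | step 9 | 1-(3-hydroxy-4,5-dimethoxyphenyl)ethanone (bought) | CC(=O)c1cc(O)c(OC)c(OC)c1
F3 | step 9 | 1-[3,4-dimethoxy-5-(methoxymethoxy)phenyl]ethanone | CC(=O)c1cc(OCOC)c(OC)c(OC)c1
F4 | step 9 | 2-bromo-1-[3,4-dimethoxy-5-(methoxymethoxy)phenyl]ethanone | BrCC(=O)c1cc(OCOC)c(OC)c(OC)c1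
F5 | step 9 | (1S)-2-bromo-1-[3,4-dimethoxy-5-(methoxymethoxy)phenyl]ethanol | COc1cc([C@H](O)CBr)cc(OCOC)c1OC
F6 | step 9 | 6-{(1R)-2-bromo-1-[3,4-dimethoxy-5-(methoxymethoxy)phenyl]ethoxy}-3-geranyl-2,4-bis(methoxymethoxy)benzaldehyde | COc1cc([C@@H](Oc2cc(OCOC)c(C/C=C(\C)CCC=C(C)C)c(OCOC)c2C=O)CBr)cc(OCOC)c1OC
F7 | step 8 | 4-geranyl-2-iodo-3,5-bis(methoxymethoxy)phenol | COCOc1cc(O)c(I)c(OCOC)c1C/C=C(\C)CCC=C(C)C
F8 | step 8 | 4-geranyl-2-iodo-3,5-bis(methoxymethoxy)phenyl 3,4-dimethoxy-5-(methoxymethoxy)benzoate | COCOc1cc(OC(=O)c2cc(OC)c(OC)c(OCOC)c2)c(I)c(OCOC)c1C/C=C(\C)CCC=C(C)C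
F9 | step 8 | 5-{1-[4-geranyl-2-iodo-3,5-bis(methoxymethoxy)phenoxy]ethenyl}-1,2-dimethoxy-3-(methoxymethoxy)benzene | COCOc1cc(OC(=C)c2cc(OC)c(OC)c(OCOC)c2)c(I)c(OCOC)c1C/C=C(\C)CCC=C(C)C
F10 | step 10 | (2S)-2-{3,4-dimethoxy-5-[(trimethylsilyl)oxy]phenyl}-6-geranyl-5,7-bis[(trimethylsilyl)oxy]chroman-4-one | COc1cc([C@@H]2CC(=O)c3c(cc(O[Si](C)(C)C)c(C/C=C(\C)CCC=C(C)C)c3O[Si](C)(C)C)O2)cc(O[Si](C)(C)C)c1OC
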